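Atom labels used throughout: the lactone half carries lignan numbers (C9 carbonyl, C8 α-carbon, C7 its methylene, C8' β-carbon, C7' its methylene, C9' the OCH2 carbon); the dihydrobenzofuran atoms are double-primed (O1'', C2'', C3'', C3a'', C5'', C7''). Ring A is the guaiacyl ring on C7', ring B the lactone, ring C the benzo ring, ring D the dihydrofuran, ring E the guaiacyl ring on C2''.

## Analysis of the target

Isolappaol A (30) is a sesquilignan: a 2,3-disubstituted γ-butyrolactone (ring B) whose C8' carries the 4-hydroxy-3-methoxybenzyl group of ring A and whose C8 is joined through the methylene C7 to C5'' of a 2-aryl-3-hydroxymethyl-7-methoxy-2,3-dihydrobenzofuran (rings C and D, with ring E on C2''). It has four stereocentres in two pairs: C8 (R) and C8' (R), trans on ring B, and C2'' (S) and C3'' (R), trans on ring D. The pairs are insulated from each other by C7 and ring C, so neither can induce the other; each must be made in absolute form, and a mismatch gives a diastereomer, not the enantiomer. Within each pair the trans relation is the thermodynamically preferred one, because C8 is epimerisable next to the lactone carbonyl and C2'' is a benzylic ether carbon para to an oxygen donor and can re-ionise; only C8' and C3'' therefore need absolute control. The sensitive groups are the two free phenols (oxidation, and opening of ring D through a quinone methide from the ring E phenoxide), the lactone (hydrolysis, epimerisation), the benzylic C2''–O bond (acid, hydrogenolysis) and the primary alcohol. The hard part is C8': it sits between three methylene groups with no neighbouring functional group through which a reagent could address it, and the two electron-rich halves must be joined at C7 without disturbing it. The strategy rests on one feature: ring A, C7', C8' and one further methylene are the carbon skeleton of eugenol (1), and ring B (C8', C9', O, C9, C8) is a 3-substituted cyclobutanone with one oxygen inserted beside the carbonyl. In that cyclobutanone C8' lies on a mirror plane, so the choice of which C–C(=O) bond receives the oxygen creates the stereocentre.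

## Retrosynthetic reasoning

**30 ⇐ 29.** Both phenols are carried as silyl ethers (tert-butyldimethylsilyl on ring A, triisopropylsilyl on ring E) and released last by buffered fluoride. No skeletal bond is touched, and the primary alcohol travels free from the moment it is formed.

**29 ⇐ 28 ⇐ 12 + 27.** The bond cut is C7–C5'', between the exocyclic methylene carbon of the lactone and ring C. It is cut there and not at C8–C7 because the aryl bromide already present in the commercial ring C building block 15 then becomes the coupling handle directly (as boronate 27), and C7 is supplied as a one-carbon unit on the lactone 12. The forward reaction is a rhodium-catalysed conjugate addition of the aryl group to the exocyclic alkene. It forms C8 by protonation without control, so 28 is taken as an epimer mixture and drained by base to the more stable trans lactone 29, C8 following C8'. The gain is convergence: two fragments of similar size, each with its own absolute stereocentre.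

**12 ⇐ 10 ⇐ 8.** The exocyclic methylene is put on the parent lactone 8 by a Mannich reaction of its enolate 9 and elimination through the ammonium salt 11. Nothing stereochemical is created; the only requirement is that C8' survives, so the elimination must be mild enough not to move the double bond into the ring.

**8 ⇐ 6 (key disconnection).** The O–C9' bond is cut: lactone 8 is cyclobutanone 6 plus one oxygen. 6 is achiral, with its mirror plane through the carbonyl carbon and C8'. The forward reaction, an oxygen insertion by a peracid on a chiral Lewis acid, has to tell the two enantiotopic ring methylene groups apart. This is the place for the one catalyst-controlled step of the route, because C8' has no adjacent functional group for any other asymmetric method to use, and desymmetrisation needs none.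

**6 ⇐ 5 ⇐ 2 + 4 ⇐ 1 + 3.** Two ring bonds of the cyclobutanone are cut: a (2+2) cycloaddition of the alkene of silylated eugenol 2 with dichloroketene 4 (from 3), then reductive removal of both chlorines from 5. The allyl chain of 1 supplies C7', C8' and one ring methylene; the ketene supplies the carbonyl carbon C9 and the other methylene. Which of the two methylenes ends as C9' and which as C8 is decided only in the key step. Because they are enantiotopic, this bookkeeping has no consequence.

**27 ⇐ 26.** The C–B bond comes from the C–Br bond by palladium-catalysed borylation.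

**26 ⇐ 25.** The O1''–C2'' bond is cut. In the forward direction the phenol of 25 closes onto the benzylic carbon through a cation stabilised by ring E. Ionisation makes the attack selective for C2'' over the primary carbinol carbon, which would also give a five-membered ring. Under reversible conditions the trans ring results, so C2'' takes its configuration from C3'' and ring D needs only one controlled stereocentre.

**25 ⇐ 24 ⇐ 23 ⇐ 21 + 14.** The C2''–C3'' bond is cut as an auxiliary-controlled aldol between the arylacetyl imide 21 and the silylated vanillin 14 (from 13). The auxiliary sets C3''. Reduction turns the acyl carbon into the hydroxymethyl group and releases the auxiliary (24), and the allyl ether is then removed (25).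

**21 ⇐ 19 ⇐ 17 ⇐ 16 ⇐ 15.** The arylacetic acid 19 comes from 5-bromo-o-vanillin 15 by allyl protection and a one-carbon homologation through the enol ether 17 and aldehyde 18. The aldehyde carbon of 15 becomes C3'', its hydroxyl oxygen O1'', and its bromine marks C5''.

## Alternatives that were turned down

**Alternative 1:** Both carbon–carbon bonds that hold the lactone substituents, C7'–C8' and C8–C7, are cut, leaving a chiral butenolide as linchpin. In the forward key step the lithiated ring A dithiane A2 adds to the β-carbon of the (5R)-menthyloxy butenolide A1 on the face away from the menthyloxy group, and the resulting enolate is alkylated in the same flask by the dihydrobenzofuran benzylic bromide A3, giving the all-trans adduct A4.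
- For it: three fragments are joined in one operation, and both lactone stereocentres are fixed by a stoichiometric acetal auxiliary of well-understood sense. The trans relation arises directly, with no equilibration.
- Against it, for this target: A3 needs an extra carbon installed at C5'' and is a para-alkoxybenzyl bromide prone to ionisation. After the key step the dithiane must be removed reductively in the presence of the benzylic C2''–O bond of ring D, and the acetal carbon must be reduced to the C9' methylene. The auxiliary is stoichiometric.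
- Comparison: Alternative 1 is stronger on convergence and on the certainty of the relative and absolute configuration at C8 and C8'. The chosen strategy offers in its place a catalytic origin of C8' from an achiral intermediate three steps from eugenol, a lactone branch free of sulfur and auxiliary, and direct use of the aryl bromide as coupling handle. The price is a catalyst-controlled step of less certain selectivity and one equilibration step.

**Alternative 2:** Ring D is traced back to a six-membered flavanone, and the C3''–C3a'' bond is made by migration of the ring C carbon. In the forward key step the (2S)-flavanone A5 is treated with a hypervalent aryliodine diacetate and strong acid in an orthoformate medium; the enol ether forms, C3 is iodinated and the ring C carbon shifts from the carbonyl carbon to C3, contracting the pyranone to the trans dihydrobenzofuran ester A6.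
- For it: A5 is reachable in two condensation steps from simple aromatic carbonyl compounds, the ester sits where the hydroxymethyl group is needed, and trans is the stable arrangement.
- Against it: the absolute configuration rests entirely on C2 of A5, a centre that racemises by reversible retro-oxa-Michael ring opening under acid or base, and the key step is run in strong acid. With an electron-rich 4-oxygenated aryl group on C2, migration of that aryl group and dehydrogenation of the heterocycle compete with ring contraction. Three electron-rich rings face a strong oxidant, which forces an acyl protecting group. The strategy does nothing for C8'.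
- Comparison: if enantiopure A5 were at hand, this would reach ring D in fewer steps than the auxiliary sequence used here, and on that point it is stronger. The chosen strategy offers instead a C3'' that is set by an auxiliary and cannot racemise once reduced, and it spends its single catalyst-controlled step on the lactone, which Alternative 2 leaves unsolved.

**Alternative 3:** The C2''–C3'' bond of ring D is cut. In the forward key step a chiral dirhodium tetracarboxylate (divalent rhodium) decomposes the aryldiazoacetate A7, and the carbenoid inserts into the benzylic C–H bond of the O–CH2–aryl ether, closing ring D. Methoxide in the same flask then epimerises the ester-bearing carbon, so that the trans ester A8 results.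
- For it: the step is catalytic, the C–H bond is doubly activated (next to oxygen and benzylic), and insertion through a five-membered transition state is the favoured mode. C2'' is set by the catalyst and C3'' follows by equilibration. From 15 it is about as long as the sequence used here and needs no auxiliary; on catalytic economy for ring D it is stronger.
- Against it: oxonium ylide formation at the ether oxygen followed by a benzyl shift, and attack of the carbenoid on the electron-rich ring E, compete with insertion. The methoxide used for epimerisation also cleaves aryl silyl ethers. Diazo transfer adds a hazardous operation. C8' is again untouched.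
- Comparison: the chosen strategy prefers to place its one selectivity-critical catalytic step on C8', where no auxiliary handle exists, and to build ring D by stoichiometric but routine chemistry. If step economy for ring D became decisive, A8 could be reduced and borylated and would enter the same coupling.

Key step: step 4

Assumption: the sense of induction of the scandium–N,N'-dioxide catalyst on 6 is not derived from a model here; the ligand enantiomer (from the L- or the D-amino acid) that delivers the (4R)-lactone 8 is used, and the configuration of 8 is to be confirmed by correlation before the route is continued.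

## Route

Step 1
Reactants: 1 eugenol
Product: 2 tert-butyl[2-methoxy-4-(prop-2-en-1-yl)phenoxy]dimethylsilane
Conditions: TBSCl, imidazole, DMF, rt
Reagents that add atoms: tert-butyldimethylsilyl chloride, CC(C)(C)[Si](C)(C)Cl
Why: Standard imidazole-assisted silylation of a phenol; the silyl ether masks the phenol against the ZnCl2 of step 2, the peracid of step 4 and the amide base of step 5.

Step 2
Reactants: 2 tert-butyl[2-methoxy-4-(prop-2-en-1-yl)phenoxy]dimethylsilane; 3 trichloroacetyl chloride
Product: 5 rac-2,2-dichloro-3-{[4-(tert-butyldimethylsilyloxy)-3-methoxyphenyl]methyl}cyclobutan-1-one, via dichloroketene 4 (not isolated)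
Conditions: Zn–Cu couple, POCl3, Et2O, slow addition of 3, 35 °C
Reagents that add atoms: none
Why: Thermal (2+2) cycloaddition of dichloroketene 4 (zinc dechlorination of 3) to the terminal alkene; the CH2 terminus bonds to the ketene carbonyl carbon and the substituted carbon to CCl2, the known regiochemistry for monosubstituted alkenes, and POCl3 ties up ZnCl2 so that the silyl ether is spared. The product is racemic, which does not matter because step 3 removes the chirality.

Step 3
Reactants: 5 rac-2,2-dichloro-3-{[4-(tert-butyldimethylsilyloxy)-3-methoxyphenyl]methyl}cyclobutan-1-one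
Product: 6 3-{[4-(tert-butyldimethylsilyloxy)-3-methoxyphenyl]methyl}cyclobutan-1-one
Conditions: Zn dust, AcOH, rt to 50 °C
Reagents that add atoms: none
Why: Reductive dehalogenation of an α,α-dichloroketone by zinc in acetic acid through zinc enolates; 6 is achiral, with a mirror plane through the carbonyl carbon, C3 and the benzylic carbon.

Step 4
Reactants: 6 3-{[4-(tert-butyldimethylsilyloxy)-3-methoxyphenyl]methyl}cyclobutan-1-one
Product: 8 (4R)-4-{[4-(tert-butyldimethylsilyloxy)-3-methoxyphenyl]methyl}oxolan-2-one, via Criegee peroxy adduct 7 (not isolated)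
Conditions: Sc(OTf)3 (5 mol %), chiral N,N'-dioxide ligand (bis-N-oxide of two pipecolic acid 2,6-diisopropylanilide units joined at nitrogen by a propane-1,3-diyl chain, 5 mol %), mCPBA (1.3 equiv), EtOAc, −20 °C
Reagents that add atoms: m-chloroperbenzoic acid, OOC(=O)c1cccc(Cl)c1
Why: The scandium triflate–N,N'-dioxide complex binds the carbonyl oxygen of 6 and the peracid adds to give the Criegee adduct 7. In 7 the ring C–C bond that lies antiperiplanar to the O–O bond migrates from carbon to oxygen with retention while m-chlorobenzoate leaves, which forms the O–C9' bond. Ring B is thus made by a 1,2-shift that enlarges the four-membered ring to the five-membered lactone, not by a cyclisation, and relief of cyclobutanone strain keeps the step fast at −20 °C. No bond at C8' is made or broken: C8' becomes a stereocentre because the two enantiotopic methylene arms become different, and the chiral ligand sphere on scandium (catalyst control) decides which arm is antiperiplanar to the peroxide bond. The closest known reaction type is the catalytic enantioselective Baeyer–Villiger desymmetrisation of prochiral 3-substituted cyclobutanones by chiral Lewis acid–peracid systems or by monooxygenases. The only selectivity required is between enantiotopic groups; regioselectivity is no issue because both migrating carbons are methylene groups of the same kind, and chemoselectivity is secured because the strained ketone reacts far faster than the silyl-protected arene. The demanding point is that the discriminating substituent is a flexible benzyl group and not an aryl group attached directly to the ring.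

Step 5
Reactants: 8 (4R)-4-{[4-(tert-butyldimethylsilyloxy)-3-methoxyphenyl]methyl}oxolan-2-one
Product: 10 (3S,4R)-4-{[4-(tert-butyldimethylsilyloxy)-3-methoxyphenyl]methyl}-3-[(dimethylamino)methyl]oxolan-2-one, via lithium enolate 9 (not isolated)
Conditions: LiN(iPr)2, THF, −78 °C; dimethyl(methylidene)ammonium iodide, −78 °C to rt
Reagents that add atoms: dimethyl(methylidene)ammonium iodide (Eschenmoser's salt), C[N+](C)=C.[I-]
Why: Mannich reaction of the lithium enolate 9 with the preformed iminium salt, the usual first half of a lactone α-methylenation; attack anti to the C8' substituent should give mainly the trans isomer, but this new centre is removed again in step 6 and C8' is not acidic.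

Step 6
Reactants: 10 (3S,4R)-4-{[4-(tert-butyldimethylsilyloxy)-3-methoxyphenyl]methyl}-3-[(dimethylamino)methyl]oxolan-2-one
Product: 12 (4R)-4-{[4-(tert-butyldimethylsilyloxy)-3-methoxyphenyl]methyl}-3-methylideneoxolan-2-one, via trimethylammonium iodide 11 (not isolated)
Conditions: MeI, MeOH, rt; then aq. NaHCO3, CH2Cl2, rt
Reagents that add atoms: none
Why: Quaternisation with iodomethane and E1cB (Hofmann-type) loss of trimethylamine from the β-ammonio lactone 11; aqueous NaHCO3 suffices for the elimination but is too weak to move the exocyclic double bond into the ring, which would erase C8'.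

Step 7
Reactants: 13 vanillin
Product: 14 3-methoxy-4-[tri(propan-2-yl)silyloxy]benzaldehyde
Conditions: TIPSCl, imidazole, DMF, rt
Reagents that add atoms: triisopropylsilyl chloride, CC(C)[Si](Cl)(C(C)C)C(C)C
Why: Silylation of the phenol; the triisopropylsilyl ether is chosen because it withstands the acid of step 15 and the basic media of steps 16 to 18 better than a tert-butyldimethylsilyl ether.

Step 8
Reactants: 15 5-bromo-2-hydroxy-3-methoxybenzaldehyde
Product: 16 5-bromo-3-methoxy-2-(prop-2-en-1-yloxy)benzaldehyde
Conditions: allyl bromide, K2CO3, DMF, 50 °C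
Reagents that add atoms: allyl bromide, C=CCBr
Why: Williamson ether synthesis; the allyl ether is stable to ylide, aqueous acid, chlorite, boron triflate and borohydride and is removed in step 14 under neutral conditions that leave the aryl bromide and the silyl ether alone.

Step 9
Reactants: 16 5-bromo-3-methoxy-2-(prop-2-en-1-yloxy)benzaldehyde
Product: 17 5-bromo-1-methoxy-3-(2-methoxyethenyl)-2-(prop-2-en-1-yloxy)benzene (E/Z mixture)
Conditions: Ph3P(CH2OMe)Cl, KOtBu, THF, 0 °C to rt
Reagents that add atoms: (methoxymethyl)triphenylphosphonium chloride, COC[P+](c1ccccc1)(c1ccccc1)c1ccccc1.[Cl-]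
Why: Wittig reaction with the methoxymethylidene ylide, the first half of a one-carbon homologation of an aldehyde that has no α-hydrogen; the alkene geometry is inconsequential.

Step 10
Reactants: 17 5-bromo-1-methoxy-3-(2-methoxyethenyl)-2-(prop-2-en-1-yloxy)benzene
Product: 19 [5-bromo-3-methoxy-2-(prop-2-en-1-yloxy)phenyl]acetic acid, via arylacetaldehyde 18 (not isolated)
Conditions: 2 M HCl, THF, 45 °C; then NaClO2, NaH2PO4, 2-methyl-2-butene, t-BuOH–H2O, 0 °C to rt
Reagents that add atoms: water, O; sodium chlorite, [Na+].[O-]Cl=O
Why: Acid hydrolysis of the enol ether gives the arylacetaldehyde 18, which is oxidised without purification by the Pinnick chlorite oxidation; 2-methyl-2-butene scavenges hypochlorous acid so that the allyl ether and the electron-rich ring are not chlorinated.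

Step 11
Reactants: 19 [5-bromo-3-methoxy-2-(prop-2-en-1-yloxy)phenyl]acetic acid
Product: 21 (4S)-4-benzyl-3-{[5-bromo-3-methoxy-2-(prop-2-en-1-yloxy)phenyl]acetyl}-1,3-oxazolidin-2-one, via mixed pivalic anhydride 20 (not isolated)
Conditions: PivCl, Et3N, THF, −20 °C; then LiCl, (S)-4-benzyl-1,3-oxazolidin-2-one, rt
Reagents that add atoms: (4S)-4-benzyl-1,3-oxazolidin-2-one, O=C1N[C@@H](Cc2ccccc2)CO1
Why: N-Acylation of the oxazolidinone through the mixed anhydride 20 under LiCl/Et3N conditions, which need no strong base and so leave the acidic benzylic methylene alone.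

Step 12
Reactants: 21 (4S)-4-benzyl-3-{[5-bromo-3-methoxy-2-(prop-2-en-1-yloxy)phenyl]acetyl}-1,3-oxazolidin-2-one; 14 3-methoxy-4-[tri(propan-2-yl)silyloxy]benzaldehyde
Product: 23 (4S)-4-benzyl-3-[(2S,3S)-2-[5-bromo-3-methoxy-2-(prop-2-en-1-yloxy)phenyl]-3-hydroxy-3-{3-methoxy-4-[tri(propan-2-yl)silyloxy]phenyl}propanoyl]-1,3-oxazolidin-2-one, via dibutylboron enolate 22 (not isolated)
Conditions: Bu2BOTf, iPr2NEt, CH2Cl2, 0 °C; 14, −78 to 0 °C; pH 7 buffer, MeOH, H2O2, 0 °C
Reagents that add atoms: none
Why: Evans syn-aldol reaction: soft enolisation gives the Z-boron enolate 22, which reacts through a closed chair (Zimmerman–Traxler) transition state on the enolate face away from the benzyl group of the auxiliary in its dipole-opposed conformation, so the aryl-bearing carbon (later C3'') is set by the auxiliary. The carbinol centre is formed syn but is not needed later, because step 15 passes through a cation.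

Step 13
Reactants: 23 (4S)-4-benzyl-3-[(2S,3S)-2-[5-bromo-3-methoxy-2-(prop-2-en-1-yloxy)phenyl]-3-hydroxy-3-{3-methoxy-4-[tri(propan-2-yl)silyloxy]phenyl}propanoyl]-1,3-oxazolidin-2-one
Product: 24 (1S,2R)-2-[5-bromo-3-methoxy-2-(prop-2-en-1-yloxy)phenyl]-1-{3-methoxy-4-[tri(propan-2-yl)silyloxy]phenyl}propane-1,3-diol
Conditions: LiBH4, MeOH (1 equiv), THF, 0 °C
Reagents that add atoms: none
Why: Reductive cleavage of the N-acyl oxazolidinone by LiBH4 gives the primary alcohol and returns the auxiliary; the aryl-bearing stereocentre is then no longer next to a carbonyl group and cannot epimerise.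

Step 14
Reactants: 24 (1S,2R)-2-[5-bromo-3-methoxy-2-(prop-2-en-1-yloxy)phenyl]-1-{3-methoxy-4-[tri(propan-2-yl)silyloxy]phenyl}propane-1,3-diol
Product: 25 (1S,2R)-2-(5-bromo-2-hydroxy-3-methoxyphenyl)-1-{3-methoxy-4-[tri(propan-2-yl)silyloxy]phenyl}propane-1,3-diol
Conditions: Pd(PPh3)4 (5 mol %), morpholine, THF, rt
Reagents that add atoms: none
Why: Tsuji–Trost deallylation: zerovalent palladium ionises the allyl aryl ether to a π-allyl complex that morpholine captures; at room temperature oxidative addition into the electron-rich aryl bromide does not compete.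

Step 15
Reactants: 25 (1S,2R)-2-(5-bromo-2-hydroxy-3-methoxyphenyl)-1-{3-methoxy-4-[tri(propan-2-yl)silyloxy]phenyl}propane-1,3-diol
Product: 26 [(2S,3R)-5-bromo-7-methoxy-2-{3-methoxy-4-[tri(propan-2-yl)silyloxy]phenyl}-2,3-dihydro-1-benzofuran-3-yl]methanol
Conditions: TsOH·H2O (10 mol %), CH2Cl2 (dilute), 0 °C to rt
Reagents that add atoms: none
Why: Acid-catalysed SN1 etherification: the benzylic alcohol ionises to a cation stabilised by the para silyloxy group of ring E and the phenol oxygen closes the five-membered ring D, while the primary hydroxyl cannot ionise and so is not attacked. Ring closure is reversible under acid, so the more stable trans isomer should accumulate and C2'' (S) is set by C3''.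

Step 16
Reactants: 26 [(2S,3R)-5-bromo-7-methoxy-2-{3-methoxy-4-[tri(propan-2-yl)silyloxy]phenyl}-2,3-dihydro-1-benzofuran-3-yl]methanol
Product: 27 [(2S,3R)-7-methoxy-2-{3-methoxy-4-[tri(propan-2-yl)silyloxy]phenyl}-5-(4,4,5,5-tetramethyl-1,3,2-dioxaborolan-2-yl)-2,3-dihydro-1-benzofuran-3-yl]methanol
Conditions: B2pin2, PdCl2(dppf) (3 mol %), KOAc, 1,4-dioxane, 85 °C
Reagents that add atoms: bis(pinacolato)diboron, CC1(C)OB(OC1(C)C)B1OC(C)(C)C(C)(C)O1
Why: Miyaura borylation (oxidative addition of zerovalent palladium into the C–Br bond, acetate-assisted transmetalation with the diboron, reductive elimination); the free primary alcohol, the silyl ether and the benzylic ether tolerate KOAc.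

Step 17
Reactants: 12 (4R)-4-{[4-(tert-butyldimethylsilyloxy)-3-methoxyphenyl]methyl}-3-methylideneoxolan-2-one; 27 [(2S,3R)-7-methoxy-2-{3-methoxy-4-[tri(propan-2-yl)silyloxy]phenyl}-5-(4,4,5,5-tetramethyl-1,3,2-dioxaborolan-2-yl)-2,3-dihydro-1-benzofuran-3-yl]methanol
Product: 28 (4R)-4-{[4-(tert-butyldimethylsilyloxy)-3-methoxyphenyl]methyl}-3-{[(2S,3R)-3-(hydroxymethyl)-7-methoxy-2-{3-methoxy-4-[tri(propan-2-yl)silyloxy]phenyl}-2,3-dihydro-1-benzofuran-5-yl]methyl}oxolan-2-one (C3 epimer mixture)
Conditions: [Rh(OH)(cod)]2 (3 mol %), K3PO4 (0.5 equiv), 1,4-dioxane–H2O (10:1), 40 °C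
Reagents that add atoms: none
Why: Rhodium-catalysed 1,4-addition of an arylboron reagent to an activated 1,1-disubstituted alkene (Hayashi–Miyaura type): aryl transfer from boron to the monovalent rhodium hydroxide, insertion of the exocyclic alkene to an oxa-π-allyl rhodium enolate and protonolysis by water form the C7–C5'' bond. C8 arises by an uncontrolled protonation and is corrected in step 18; C8', C2'' and C3'' are not involved.

Step 18
Reactants: 28 (4R)-4-{[4-(tert-butyldimethylsilyloxy)-3-methoxyphenyl]methyl}-3-{[(2S,3R)-3-(hydroxymethyl)-7-methoxy-2-{3-methoxy-4-[tri(propan-2-yl)silyloxy]phenyl}-2,3-dihydro-1-benzofuran-5-yl]methyl}oxolan-2-one (C3 epimer mixture)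
Product: 29 (3R,4R)-4-{[4-(tert-butyldimethylsilyloxy)-3-methoxyphenyl]methyl}-3-{[(2S,3R)-3-(hydroxymethyl)-7-methoxy-2-{3-methoxy-4-[tri(propan-2-yl)silyloxy]phenyl}-2,3-dihydro-1-benzofuran-5-yl]methyl}oxolan-2-one
Conditions: DBU (0.3 equiv), anhydrous toluene, rt to 40 °C
Reagents that add atoms: none
Why: Base-mediated epimerisation through the lactone enolate; the trans-2,3-disubstituted butyrolactone is the more stable epimer (substrate control from C8'), and C8', C2'' and C3'' are not acidic. Anhydrous conditions keep the aryl silyl ethers in place.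

Step 19
Reactants: 29 (3R,4R)-4-{[4-(tert-butyldimethylsilyloxy)-3-methoxyphenyl]methyl}-3-{[(2S,3R)-3-(hydroxymethyl)-7-methoxy-2-{3-methoxy-4-[tri(propan-2-yl)silyloxy]phenyl}-2,3-dihydro-1-benzofuran-5-yl]methyl}oxolan-2-one
Product: 30 isolappaol A
Conditions: Bu4NF, AcOH, THF, 0 °C to rt
Reagents that add atoms: none
Why: Fluoride cleavage of both aryl silyl ethers; acetic acid buffers the phenoxides, so C8 does not epimerise and ring D does not open through a quinone methide.

## Compound list

1 | eugenol, 2-methoxy-4-(prop-2-en-1-yl)phenol | COc1cc(CC=C)ccc1O | starting material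
2 | tert-butyl[2-methoxy-4-(prop-2-en-1-yl)phenoxy]dimethylsilane | COc1cc(CC=C)ccc1O[Si](C)(C)C(C)(C)C | intermediate
3 | trichloroacetyl chloride | ClC(=O)C(Cl)(Cl)Cl | starting material
4 | dichloroketene | ClC(Cl)=C=O | intermediate (not isolated)
5 | rac-2,2-dichloro-3-{[4-(tert-butyldimethylsilyloxy)-3-methoxyphenyl]methyl}cyclobutan-1-one | COc1cc(CC2CC(=O)C2(Cl)Cl)ccc1O[Si](C)(C)C(C)(C)C | intermediate
6 | 3-{[4-(tert-butyldimethylsilyloxy)-3-methoxyphenyl]methyl}cyclobutan-1-one | COc1cc(CC2CC(=O)C2)ccc1O[Si](C)(C)C(C)(C)C | intermediate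
7 | Criegee adduct, 3-{[4-(tert-butyldimethylsilyloxy)-3-methoxyphenyl]methyl}-1-hydroxycyclobutyl 3-chlorobenzenecarboperoxoate | COc1cc(CC2CC(O)(OOC(=O)c3cccc(Cl)c3)C2)ccc1O[Si](C)(C)C(C)(C)C | intermediate (not isolated)
8 | (4R)-4-{[4-(tert-butyldimethylsilyloxy)-3-methoxyphenyl]methyl}oxolan-2-one | COc1cc(C[C@H]2COC(=O)C2)ccc1O[Si](C)(C)C(C)(C)C | intermediate
9 | lithium enolate of 8, lithium (3R)-3-{[4-(tert-butyldimethylsilyloxy)-3-methoxyphenyl]methyl}-2,3-dihydrofuran-5-olate | [Li+].COc1cc(C[C@H]2COC([O-])=C2)ccc1O[Si](C)(C)C(C)(C)C | intermediate (not isolated)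
10 | (3S,4R)-4-{[4-(tert-butyldimethylsilyloxy)-3-methoxyphenyl]methyl}-3-[(dimethylamino)methyl]oxolan-2-one | COc1cc(C[C@H]2COC(=O)[C@@H]2CN(C)C)ccc1O[Si](C)(C)C(C)(C)C | intermediate
11 | {[(3S,4R)-4-{[4-(tert-butyldimethylsilyloxy)-3-methoxyphenyl]methyl}-2-oxooxolan-3-yl]methyl}trimethylammonium iodide | COc1cc(C[C@H]2COC(=O)[C@@H]2C[N+](C)(C)C)ccc1O[Si](C)(C)C(C)(C)C.[I-] | intermediate (not isolated)
12 | (4R)-4-{[4-(tert-butyldimethylsilyloxy)-3-methoxyphenyl]methyl}-3-methylideneoxolan-2-one | COc1cc(C[C@H]2COC(=O)C2=C)ccc1O[Si](C)(C)C(C)(C)C | intermediate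
13 | vanillin, 4-hydroxy-3-methoxybenzaldehyde | COc1cc(C=O)ccc1O | starting material
14 | 3-methoxy-4-[tri(propan-2-yl)silyloxy]benzaldehyde | COc1cc(C=O)ccc1O[Si](C(C)C)(C(C)C)C(C)C | intermediate
15 | 5-bromo-2-hydroxy-3-methoxybenzaldehyde (5-bromo-o-vanillin) | COc1cc(Br)cc(C=O)c1O | starting material
16 | 5-bromo-3-methoxy-2-(prop-2-en-1-yloxy)benzaldehyde | COc1cc(Br)cc(C=O)c1OCC=C | intermediate
17 | 5-bromo-1-methoxy-3-(2-methoxyethenyl)-2-(prop-2-en-1-yloxy)benzene, E/Z mixture | COC=Cc1cc(Br)cc(OC)c1OCC=C | intermediate
18 | [5-bromo-3-methoxy-2-(prop-2-en-1-yloxy)phenyl]acetaldehyde | O=CCc1cc(Br)cc(OC)c1OCC=C | intermediate (not isolated)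
19 | [5-bromo-3-methoxy-2-(prop-2-en-1-yloxy)phenyl]acetic acid | OC(=O)Cc1cc(Br)cc(OC)c1OCC=C | intermediate
20 | [5-bromo-3-methoxy-2-(prop-2-en-1-yloxy)phenyl]acetic 2,2-dimethylpropanoic anhydride | CC(C)(C)C(=O)OC(=O)Cc1cc(Br)cc(OC)c1OCC=C | intermediate (not isolated)
21 | (4S)-4-benzyl-3-{[5-bromo-3-methoxy-2-(prop-2-en-1-yloxy)phenyl]acetyl}-1,3-oxazolidin-2-one | O=C1OC[C@H](Cc2ccccc2)N1C(=O)Cc1cc(Br)cc(OC)c1OCC=C | intermediate
22 | (4S)-4-benzyl-3-[(Z)-2-[5-bromo-3-methoxy-2-(prop-2-en-1-yloxy)phenyl]-1-(dibutylboranyloxy)ethenyl]-1,3-oxazolidin-2-one | CCCCB(CCCC)O/C(=C\c1cc(Br)cc(OC)c1OCC=C)N1[C@@H](Cc2ccccc2)COC1=O | intermediate (not isolated)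
23 | (4S)-4-benzyl-3-[(2S,3S)-2-[5-bromo-3-methoxy-2-(prop-2-en-1-yloxy)phenyl]-3-hydroxy-3-{3-methoxy-4-[tri(propan-2-yl)silyloxy]phenyl}propanoyl]-1,3-oxazolidin-2-one | O=C1OC[C@H](Cc2ccccc2)N1C(=O)[C@@H](c1cc(Br)cc(OC)c1OCC=C)[C@H](O)c1ccc(O[Si](C(C)C)(C(C)C)C(C)C)c(OC)c1 | intermediate
24 | (1S,2R)-2-[5-bromo-3-methoxy-2-(prop-2-en-1-yloxy)phenyl]-1-{3-methoxy-4-[tri(propan-2-yl)silyloxy]phenyl}propane-1,3-diol | OC[C@@H](c1cc(Br)cc(OC)c1OCC=C)[C@H](O)c1ccc(O[Si](C(C)C)(C(C)C)C(C)C)c(OC)c1 | intermediate
25 | (1S,2R)-2-(5-bromo-2-hydroxy-3-methoxyphenyl)-1-{3-methoxy-4-[tri(propan-2-yl)silyloxy]phenyl}propane-1,3-diol | OC[C@@H](c1cc(Br)cc(OC)c1O)[C@H](O)c1ccc(O[Si](C(C)C)(C(C)C)C(C)C)c(OC)c1 | intermediate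
26 | [(2S,3R)-5-bromo-7-methoxy-2-{3-methoxy-4-[tri(propan-2-yl)silyloxy]phenyl}-2,3-dihydro-1-benzofuran-3-yl]methanol | Brc1cc(OC)c2c(c1)[C@H](CO)[C@@H](c1ccc(O[Si](C(C)C)(C(C)C)C(C)C)c(OC)c1)O2 | intermediate
27 | [(2S,3R)-7-methoxy-2-{3-methoxy-4-[tri(propan-2-yl)silyloxy]phenyl}-5-(4,4,5,5-tetramethyl-1,3,2-dioxaborolan-2-yl)-2,3-dihydro-1-benzofuran-3-yl]methanol | CC1(C)OB(OC1(C)C)c1cc(OC)c2c(c1)[C@H](CO)[C@@H](c1ccc(O[Si](C(C)C)(C(C)C)C(C)C)c(OC)c1)O2 | intermediate
28 | (4R)-4-{[4-(tert-butyldimethylsilyloxy)-3-methoxyphenyl]methyl}-3-{[(2S,3R)-3-(hydroxymethyl)-7-methoxy-2-{3-methoxy-4-[tri(propan-2-yl)silyloxy]phenyl}-2,3-dihydro-1-benzofuran-5-yl]methyl}oxolan-2-one, mixture of C3 (C8) epimers | COc1cc(C[C@H]2COC(=O)C2Cc2cc(OC)c3c(c2)[C@H](CO)[C@@H](c2ccc(O[Si](C(C)C)(C(C)C)C(C)C)c(OC)c2)O3)ccc1O[Si](C)(C)C(C)(C)C | intermediate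
29 | (3R,4R)-4-{[4-(tert-butyldimethylsilyloxy)-3-methoxyphenyl]methyl}-3-{[(2S,3R)-3-(hydroxymethyl)-7-methoxy-2-{3-methoxy-4-[tri(propan-2-yl)silyloxy]phenyl}-2,3-dihydro-1-benzofuran-5-yl]methyl}oxolan-2-one | COc1cc(C[C@H]2COC(=O)[C@@H]2Cc2cc(OC)c3c(c2)[C@H](CO)[C@@H](c2ccc(O[Si](C(C)C)(C(C)C)C(C)C)c(OC)c2)O3)ccc1O[Si](C)(C)C(C)(C)C | intermediate
30 | isolappaol A, (3R,4R)-3-{[(2S,3R)-2-(4-hydroxy-3-methoxyphenyl)-3-(hydroxymethyl)-7-methoxy-2,3-dihydro-1-benzofuran-5-yl]methyl}-4-[(4-hydroxy-3-methoxyphenyl)methyl]oxolan-2-one | COc1cc(C[C@H]2COC(=O)[C@@H]2Cc2cc(OC)c3c(c2)[C@H](CO)[C@@H](c2ccc(O)c(OC)c2)O3)ccc1O | target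

## Step count and least certain steps

Total: 19 steps. Longest linear sequence: 12 steps (15 to 30; steps 8 to 16, then 17 to 19). The lactone branch (steps 1 to 6) and aldehyde 14 (step 7) join it at steps 17 and 12.

**Step 4 (key step).** The most likely failure is insufficient discrimination between the two enantiotopic methylene groups, because the substituent the catalyst must read is a flexible benzyl group one atom away from the ring. An uncatalysed, racemic background oxidation by the peracid would add to this. Changes inside the step (the other ligand antipode, other amide groups on the ligand, a Baeyer–Villiger monooxygenase with O2) are tried first. Two features limit the damage: the minor enantiomer of 8 becomes a diastereomer after coupling with enantiopure 27 and can be removed there.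
- Fallback, from 6 back to 8: desymmetrise 6 by enantioselective deprotonation with a chiral lithium amide (lithium bis(1-phenylethyl)amide of the appropriate configuration) and in situ Me3SiCl at −100 °C. This gives the silyl enol ether tert-butyl[2-methoxy-4-({(1R)-3-[(trimethylsilyl)oxy]cyclobut-2-en-1-yl}methyl)phenoxy]dimethylsilane F1. Ozonolysis at −78 °C, with an indicator dye to spare the arene, and reduction of the ozonide with NaBH4 cleave the enol double bond to a carboxyl group and a hydroxymethyl group, giving (3R)-4-[4-(tert-butyldimethylsilyloxy)-3-methoxyphenyl]-3-(hydroxymethyl)butanoic acid F2. F2 closes to 8 on acidification.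

**Step 17.** Three processes threaten it: protodeboronation of the electron-rich boronate before transmetalation; migration of the exocyclic double bond of 12 into the ring under base or a rhodium hydride, which would erase C8'; and β-hydride elimination of the alkylrhodium in place of protonation.
- Fallback, from 8 and 26 back to 30: form C8–C7 by enolate alkylation in place of C7–C5'' by conjugate addition. 26 is silylated (TBSCl, imidazole) to tert-butyl{[(2S,3R)-5-bromo-7-methoxy-2-{3-methoxy-4-[tri(propan-2-yl)silyloxy]phenyl}-2,3-dihydro-1-benzofuran-3-yl]methoxy}dimethylsilane F3. Bromine–lithium exchange (n-BuLi, −78 °C) and DMF give the aldehyde (2S,3R)-3-{[(tert-butyldimethylsilyl)oxy]methyl}-7-methoxy-2-{3-methoxy-4-[tri(propan-2-yl)silyloxy]phenyl}-2,3-dihydro-1-benzofuran-5-carbaldehyde F4. NaBH4 gives the benzylic alcohol [(2S,3R)-3-{[(tert-butyldimethylsilyl)oxy]methyl}-7-methoxy-2-{3-methoxy-4-[tri(propan-2-yl)silyloxy]phenyl}-2,3-dihydro-1-benzofuran-5-yl]methanol F5. CBr4 and PPh3 give the bromide {[(2S,3R)-5-(bromomethyl)-7-methoxy-2-{3-methoxy-4-[tri(propan-2-yl)silyloxy]phenyl}-2,3-dihydro-1-benzofuran-3-yl]methoxy}(tert-butyl)dimethylsilane F6, which is used at once. The lithium enolate 9, made from 8 as in step 5, is alkylated by F6 at −78 °C anti to the C8' substituent, which gives the trans lactone directly: (3R,4R)-3-{[(2S,3R)-3-{[(tert-butyldimethylsilyl)oxy]methyl}-7-methoxy-2-{3-methoxy-4-[tri(propan-2-yl)silyloxy]phenyl}-2,3-dihydro-1-benzofuran-5-yl]methyl}-4-{[4-(tert-butyldimethylsilyloxy)-3-methoxyphenyl]methyl}oxolan-2-one F7. Bu4NF with AcOH removes the three silyl groups and gives 30. Steps 5, 6 and 16 to 18 are then not needed.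

**Step 15.** The acid needed for ionisation may also strip the silyl ether, and the benzylic cation may alkylate the electron-rich rings of a second molecule (oligomerisation) before the phenol closes the ring; equilibration to trans may also stay incomplete.
- Fallback, from 25 back to 26: change the reactive intermediate from a cation to a neutral quinone methide. Bu4NF with AcOH removes the silyl group of 25 and gives (1S,2R)-2-(5-bromo-2-hydroxy-3-methoxyphenyl)-1-(4-hydroxy-3-methoxyphenyl)propane-1,3-diol F8. Its free para-hydroxybenzyl alcohol loses water under much milder conditions (pyridinium tosylate, warm toluene) to a para-quinone methide, to which the ortho-phenol adds reversibly (5-exo-trig conjugate addition), giving the trans compound 4-[(2S,3R)-5-bromo-3-(hydroxymethyl)-7-methoxy-2,3-dihydro-1-benzofuran-2-yl]-2-methoxyphenol F9. Silylation of the phenoxide (TIPSCl, K2CO3, DMF), which leaves the neutral primary alcohol, returns to 26.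

**Step 2.** Oligomerisation of the ketene may outrun cycloaddition to a non-activated monosubstituted alkene, and ZnCl2 may remove the silyl ether.
- Fallback, from 2 back to 6: a keteniminium (2+2) cycloaddition. N,N-dimethylacetamide, Tf2O and 2,4,6-collidine in refluxing 1,2-dichloroethane generate the keteniminium ion, which adds to the alkene of 2 to give N-[3-{[4-(tert-butyldimethylsilyloxy)-3-methoxyphenyl]methyl}cyclobutylidene]-N-methylmethanaminium trifluoromethanesulfonate F10. Hydrolysis with aqueous NaHCO3 gives 6 directly, and step 3 is then not needed.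

## Further compounds

F1 | step 4 | tert-butyl[2-methoxy-4-({(1R)-3-[(trimethylsilyl)oxy]cyclobut-2-en-1-yl}methyl)phenoxy]dimethylsilane | COc1cc(C[C@@H]2CC(O[Si](C)(C)C)=C2)ccc1O[Si](C)(C)C(C)(C)C
F2 | step 4 | (3R)-4-[4-(tert-butyldimethylsilyloxy)-3-methoxyphenyl]-3-(hydroxymethyl)butanoic acid | COc1cc(C[C@H](CC(O)=O)CO)ccc1O[Si](C)(C)C(C)(C)C
F3 | step 17 | tert-butyl{[(2S,3R)-5-bromo-7-methoxy-2-{3-methoxy-4-[tri(propan-2-yl)silyloxy]phenyl}-2,3-dihydro-1-benzofuran-3-yl]methoxy}dimethylsilane | Brc1cc(OC)c2c(c1)[C@H](CO[Si](C)(C)C(C)(C)C)[C@@H](c1ccc(O[Si](C(C)C)(C(C)C)C(C)C)c(OC)c1)O2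
F4 | step 17 | (2S,3R)-3-{[(tert-butyldimethylsilyl)oxy]methyl}-7-methoxy-2-{3-methoxy-4-[tri(propan-2-yl)silyloxy]phenyl}-2,3-dihydro-1-benzofuran-5-carbaldehyde | O=Cc1cc(OC)c2c(c1)[C@H](CO[Si](C)(C)C(C)(C)C)[C@@H](c1ccc(O[Si](C(C)C)(C(C)C)C(C)C)c(OC)c1)O2
F5 | step 17 | [(2S,3R)-3-{[(tert-butyldimethylsilyl)oxy]methyl}-7-methoxy-2-{3-methoxy-4-[tri(propan-2-yl)silyloxy]phenyl}-2,3-dihydro-1-benzofuran-5-yl]methanol | OCc1cc(OC)c2c(c1)[C@H](CO[Si](C)(C)C(C)(C)C)[C@@H](c1ccc(O[Si](C(C)C)(C(C)C)C(C)C)c(OC)c1)O2
F6 | step 17 | {[(2S,3R)-5-(bromomethyl)-7-methoxy-2-{3-methoxy-4-[tri(propan-2-yl)silyloxy]phenyl}-2,3-dihydro-1-benzofuran-3-yl]methoxy}(tert-butyl)dimethylsilane | BrCc1cc(OC)c2c(c1)[C@H](CO[Si](C)(C)C(C)(C)C)[C@@H](c1ccc(O[Si](C(C)C)(C(C)C)C(C)C)c(OC)c1)O2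
F7 | step 17 | (3R,4R)-3-{[(2S,3R)-3-{[(tert-butyldimethylsilyl)oxy]methyl}-7-methoxy-2-{3-methoxy-4-[tri(propan-2-yl)silyloxy]phenyl}-2,3-dihydro-1-benzofuran-5-yl]methyl}-4-{[4-(tert-butyldimethylsilyloxy)-3-methoxyphenyl]methyl}oxolan-2-one | COc1cc(C[C@H]2COC(=O)[C@@H]2Cc2cc(OC)c3c(c2)[C@H](CO[Si](C)(C)C(C)(C)C)[C@@H](c2ccc(O[Si](C(C)C)(C(C)C)C(C)C)c(OC)c2)O3)ccc1O[Si](C)(C)C(C)(C)C
F8 | step 15 | (1S,2R)-2-(5-bromo-2-hydroxy-3-methoxyphenyl)-1-(4-hydroxy-3-methoxyphenyl)propane-1,3-diol | OC[C@@H](c1cc(Br)cc(OC)c1O)[C@H](O)c1ccc(O)c(OC)c1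
F9 | step 15 | 4-[(2S,3R)-5-bromo-3-(hydroxymethyl)-7-methoxy-2,3-dihydro-1-benzofuran-2-yl]-2-methoxyphenol | Brc1cc(OC)c2c(c1)[C@H](CO)[C@@H](c1ccc(O)c(OC)c1)O2
F10 | step 2 | N-[3-{[4-(tert-butyldimethylsilyloxy)-3-methoxyphenyl]methyl}cyclobutylidene]-N-methylmethanaminium trifluoromethanesulfonate | COc1cc(CC2CC(=[N+](C)C)C2)ccc1O[Si](C)(C)C(C)(C)C.[O-]S(=O)(=O)C(F)(F)F
A1 | alternative 1 | (5R)-5-{[(1R,2S,5R)-5-methyl-2-(propan-2-yl)cyclohexyl]oxy}furan-2(5H)-one | O=C1C=C[C@H](O[C@@H]2C[C@H](C)CC[C@H]2C(C)C)O1
A2 | alternative 1 | 2-[4-(tert-butyldimethylsilyloxy)-3-methoxyphenyl]-1,3-dithiane | COc1cc(C2SCCCS2)ccc1O[Si](C)(C)C(C)(C)C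
A3 | alternative 1 | {[(2S,3R)-5-(bromomethyl)-2-[4-(tert-butyldimethylsilyloxy)-3-methoxyphenyl]-7-methoxy-2,3-dihydro-1-benzofuran-3-yl]methoxy}(tert-butyl)dimethylsilane | BrCc1cc(OC)c2c(c1)[C@H](CO[Si](C)(C)C(C)(C)C)[C@@H](c1ccc(O[Si](C)(C)C(C)(C)C)c(OC)c1)O2
A4 | alternative 1 | all-trans 3-(dihydrobenzofuran-5-ylmethyl)-4-(2-aryl-1,3-dithian-2-yl)-5-menthyloxyoxolan-2-one (tris-silyl ether) | COc1cc(C2(SCCCS2)[C@H]3[C@H](O[C@@H]4C[C@H](C)CC[C@H]4C(C)C)OC(=O)[C@@H]3Cc5cc(OC)c6c(c5)[C@H](CO[Si](C)(C)C(C)(C)C)[C@@H](c7ccc(O[Si](C)(C)C(C)(C)C)c(OC)c7)O6)ccc1O[Si](C)(C)C(C)(C)C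
A5 | alternative 2 | (2S)-6-bromo-8-methoxy-2-[3-methoxy-4-(2,2-dimethylpropanoyloxy)phenyl]-2,3-dihydro-4H-chromen-4-one | COc1cc(Br)cc2C(=O)C[C@@H](c3ccc(OC(=O)C(C)(C)C)c(OC)c3)Oc12
A6 | alternative 2 | methyl (2S,3S)-5-bromo-7-methoxy-2-[3-methoxy-4-(2,2-dimethylpropanoyloxy)phenyl]-2,3-dihydro-1-benzofuran-3-carboxylate | Brc1cc(OC)c2c(c1)[C@H](C(=O)OC)[C@@H](c1ccc(OC(=O)C(C)(C)C)c(OC)c1)O2
A7 | alternative 3 | methyl 2-[5-bromo-2-{[4-(tert-butyldimethylsilyloxy)-3-methoxyphenyl]methoxy}-3-methoxyphenyl]-2-diazoacetate | COC(=O)C(=[N+]=[N-])c1cc(Br)cc(OC)c1OCc1ccc(O[Si](C)(C)C(C)(C)C)c(OC)c1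
A8 | alternative 3 | methyl (2S,3S)-5-bromo-2-[4-(tert-butyldimethylsilyloxy)-3-methoxyphenyl]-7-methoxy-2,3-dihydro-1-benzofuran-3-carboxylate | Brc1cc(OC)c2c(c1)[C@H](C(=O)OC)[C@@H](c1ccc(O[Si](C)(C)C(C)(C)C)c(OC)c1)O2
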